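The easy step first: a first-order drain empties a tank with one time constant whatever the charge, whereas the time of a second-order step shortens as the charge rises.

    2 substrate → self-condensation product (k1 = 3.45 × 10⁻⁴ /M/s)
    substrate ⇌ isomer of the product (K2 = 3.02, k2 = 8.35 × 10⁻⁶ /s)
    crystals ⇌ target, rate k3*(cs3 - [target]) while solid is left; crystals form when [target] > cs3 (cs3 = 20 mM, k3 = 1.28 × 10⁻⁴ /s)
    substrate ⇌ target (K4 = 6.3, k4 = 1.68 × 10⁻⁵ /s)

substrate 0.10 M; time 30 h

- the target and crystals together standing at 30 h, as a percentage of the substrate charged
- concentration of target in solution at 3.0 h, in percent of saturation
- the change that raises the amount of target and crystals together at 30 h, in percent of the substrate charged most ("none" if none brings more than 2 percentage points) (green / amber / none)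
- amount of target and crystals together at 30 h, in percent of the substrate charged, after green

- green: doubling the solubility in step 3, all else as stated
- amber: doubling the dissolution coefficient of step 3, all else as stated

- a species is counted by the substrate in it: one self-condensation product counts as two
- amounts and yields of target count crystals too
- a doubled species enters its step squared and goes two at a time
- given per volume of solution although it is solid: crystals
- run time (flask): 30 h

- In this reckoning, made before the result, substrate has two exits. Condensation has a first half-life τc = 4.03 h at the charge. The two isomerisations together form a first-order drain with time constant τf = 11.0 h.
- The return steps are dropped because their times, 104 h from target and 100 h from isomer of the product, are longer than the 30 h run. Dissolution, with a time of 2.17 h, is dropped as well, since it moves material between two forms that the yield counts together.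
- The quantity carried forward is N = τf/τc = 2.74, the ratio of the drain time to the condensation time at the charge.
- With u the fraction of substrate left, du/dt = −u/τf − u·u/τc. Dividing the drain term by the whole loss and integrating until the substrate is consumed gives the first-order share (a selectivity) ln(1 + N)/N = 48.1%.
- The target's part of the drain is 66.8%, so this reckoning commits to 32.1% for y. It expects crystals, since 32.1 mM is more than the solubility of 20 mM. It says "none" for best, because N holds neither constant of the crystals, and it gives no value for sat.
- The forecast gives y = 28% (25.5% to 30.5%), sat = 60%, best = none and yb = 27.3%, which puts its y below this reckoning. Its ground: “the total is set by how much substrate flows to the target rather than by crystal kinetics”.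
- The simulation gives y = 28.3%, sat = 60.2%, best = none (green −0.75 percentage points, amber 0.053 points) and yb = 27.5%.

In the flask, half of the condensation turnover up to 30 h was done by 1.76 h, earlier than the 11 h half-life of substrate by forward conversion to target alone at 30.0 h. Self-condensation product stands at 53.7% at 30.0 h, against 51.9% reckoned from N.

In the neighbour flask, charged with 0.040 M, N falls to 1.10, which gives 32.6% condensed and 45.1% target. The computed neighbour flask holds 34.3% self-condensation product and 38.7% target at 30.0 h.

(The constants used here are invented; what happens was integrated by code.)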